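| flask | solid substrate | reagent | free catalyst | temperature | remark | time |
|---|---|---|---|---|---|---|
| cedar | 0.050 M | 0.95 equiv (in portions, 2) | 1 mol% | −5 °C | run made earlier; portions every 2.0 min |  |
| maple | 0.050 M | 0.95 equiv (in portions, 2) | 1.5 mol% | 25 °C | run made earlier; portions every 2.0 min |  |
| birch | 0.050 M | 0.47 equiv (in portions, 2) | 2 mol% | −5 °C | run made earlier; portions every 2.0 min |  |
| north-west | 0.050 M | 0.950 equiv (in portions, 2) | 2 mol% | 50 °C | the portions of reagent follow each other after 2.0 min, the first at the start | 40 min |
| south | 0.050 M | 0.950 equiv (in portions, 2) | 2 mol% | 25 °C | the portions of reagent follow each other after 2.0 min, the first at the start | 40 min |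
| east | 0.050 M | 0.950 equiv (in portions, 2) | 2 mol% | 0 °C | the portions of reagent follow each other after 2.0 min, the first at the start | 40 min |

| cedar: time / min | cedar: target / % | maple: time / min | maple: target / % | birch: time / min | birch: target / % |
|---|---|---|---|---|---|
| 60.0 | 80 | 10.0 | 94 | 120 | 44 |
| 150 | 95 | 20.0 | 93 | 240 | 46 |
| 300 | 94 | 40.0 | 95 | 360 | 49 |
| 480 | 97 | 60.0 | 95 | 480 | 49 |
| 600 | 95 | 150 | 95 | 600 | 47 |

(each reading ± 1.5 percentage points)

- amounts and yields of released group count crystals too
- given per volume of solution although it is solid: crystals, solid substrate
- what may be going on: solid substrate <-> starting material; catalyst intermediate B -> released group + catalyst intermediate C; crystals <-> released group; reagent + free catalyst <-> catalyst intermediate A; starting material + released group -> side product; starting material + catalyst intermediate A -> catalyst intermediate B; catalyst intermediate C -> free catalyst + target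
- at the start none of the solid substrate is in solution
- what has only dissolved of solid substrate counts as not reacted

* the flask with the highest amount of target, in percent of the solid substrate charged ("all alike" if they lie within 1.5 percentage points) (north-west / south / east / all alike)
* final target, as a percentage of the solid substrate charged, in north-west
* final target, as a percentage of the solid substrate charged, in south
* final target, as a percentage of the solid substrate charged, in east

1. I start from amounts. Each target takes one reagent and one solid substrate, and the catalyst comes back, so I compare the two charges. Let r be the equivalents of reagent per solid substrate.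

2. The bench rule says that final target, as a fraction of the solid substrate charged, equals r. Cedar, at r = 0.95, reads 97 % at 480 min, and birch, at r = 0.47, reads 49 % at the same time. The reagent ratio of birch to cedar is 0.495 and the ratio of these two target readings is 0.505, so in these runs reagent is the limiting reagent.

3. The rule stops working where r reaches one: beyond that, the solid substrate is the smaller charge. Here r is 0.950, below one, so for the three new flasks I reckon 95.0 %. That is the ceiling, the smaller of r and one in percent of the solid substrate charged.

4. The flasks must also reach the ceiling in 40 min. Maple read 94 % at 10.0 min, with less catalyst than south. East is my doubtful flask. It has twice cedar's catalyst, so if rate follows catalyst, its time counts as 80.0 min of cedar, before any gain from being warmer. Cedar read 80 % at 60.0 min and 95 % at 150 min. I still commit to the ceiling in each flask, which makes them alike within the margin.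

5. The forecast differs from my reckoning: it names south, with 92 % in north-west, 95 % in south and 93.5 % in east, and of north-west it says that "warmer solution holds more dissolved released group".

6. The flasks give 95.0 % in north-west, 95.0 % in south and 94.8 % in east, so the answer is all alike, against a ceiling of 95.0 %.

    solid substrate ⇌ starting material, rate k1*(cs1 - [starting material]) while solid is left; crystals form when [starting material] > cs1 (solubility = 32.0 mM, k = 0.00302 /s)
    catalyst intermediate B → released group + catalyst intermediate C (k = 0.548 /s, Ea = 65.0 kJ/mol)
    crystals ⇌ released group, rate k3*(cs3 - [released group]) while solid is left; crystals form when [released group] > cs3 (solubility = 5.60 mM, k = 0.115 /s)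
    reagent + free catalyst ⇌ catalyst intermediate A (K = 62.0 /M, k = 615 /M/s, Ea = 41.0 kJ/mol, ΔH = −4.00 kJ/mol)
    starting material + released group → side product (k = 0.0831 /M/s, Ea = 59.0 kJ/mol)
    starting material + catalyst intermediate A → catalyst intermediate B (k = 138 /M/s, Ea = 48.0 kJ/mol)
    catalyst intermediate C → free catalyst + target (k = 10.9 /s, Ea = 74.0 kJ/mol)
    (constants at 25 °C)

The neighbour of north-west, with 2.40 equiv of reagent, lies past the border. There the same reckoning gives a ceiling of 100 % and about 58.3 % of the reagent charge left over. That flask gives 99.4 % target, with 0 % of the solid substrate left, solid or dissolved, and 58 % of the charged reagent still there, unbound.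

The numbers in the tables come from a simulation with made-up constants.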